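## Retrosynthetic overview

Locants follow the 1-benzofuran-2-one numbering of the target: C3 (methylidene carbon), C3a, C4 (ester carbon), C5, C6, C7, C7a.

1. Target ⇐ reduction of a C6 aldehyde, silyl/acetal removal, Mitsunobu inversion at C4 with methacrylic acid, Mannich methylenation at C3, and convex-face reduction of the C4 ketone of a cis-fused enone lactone.
2. Lactone ring (formed second) ⇐ desilylative lactonisation of a cis γ-silyloxy acid. Cyclohexenone ring (formed first, key step) ⇐ intramolecular aldol condensation of a 1,5-diketone that creates the C5=C6 bond.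
3. 1,5-Diketone acid ⇐ ozonolysis/chlorite cleavage of an allyl and a 2-substituted propenyl group in a ketone made from a Weinreb amide (fragment C) and a Grignard reagent (fragment A).
4. Fragment C ⇐ ethyl (S)-4-chloro-3-hydroxybutanoate: epoxide, copper-catalysed opening by the alkenyl metal from 2-bromoacrolein diethyl acetal (fragment B), Fráter–Seebach anti-allylation (sets C7a and C3a).
5. Fragment A ⇐ Evans allylation of a propanoyl oxazolidinone (side-chain stereocentre), reduction, bromination, hydroboration, silylation.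

Assumption: metal enolates, alkoxides and carbanions that are only the deprotonated form of a numbered compound are not numbered separately, and aqueous quenches are balanced with water.

## Route

**Fragment A (side chain)**

Step 1
Reactants: 1 (4R)-4-benzyl-1,3-oxazolidin-2-one
Product: 2 (4R)-4-benzyl-3-propanoyl-1,3-oxazolidin-2-one
Conditions: EtCOCl, Et3N, DMAP (cat.), CH2Cl2, 0 °C to rt
Reagents that add atoms: propanoyl chloride, CCC(=O)Cl
Why: DMAP-catalysed N-acylation gives the imide needed for auxiliary-controlled alkylation, and the auxiliary stereocentre is not involved.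

Step 2
Reactants: 2 propanoyl imide
Product: 3 (4R)-4-benzyl-3-[(2S)-2-methylpent-4-enoyl]-1,3-oxazolidin-2-one
Conditions: NaN(SiMe3)2, THF, −78 °C; allyl iodide, −78 to −45 °C
Reagents that add atoms: 3-iodoprop-1-ene (allyl iodide), C=CCI
Why: Evans asymmetric alkylation: the chelated Z sodium enolate is shielded on one face by the benzyl group, so the allyl group enters from the other face and sets the (2S) centre that becomes the side-chain stereocentre.

Step 3
Reactants: 3 alkylated imide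
Product: 4 (2S)-2-methylpent-4-en-1-ol
Conditions: LiBH4, H2O (1 equiv), Et2O, 0 °C
Reagents that add atoms: none
Why: Hydride reduction of the exocyclic imide carbonyl releases the primary alcohol without touching the α-stereocentre, and the auxiliary is recovered.

Step 4
Reactants: 4 alcohol
Product: 5 (4S)-5-bromo-4-methylpent-1-ene
Conditions: CBr4, PPh3, CH2Cl2, 0 °C
Reagents that add atoms: tetrabromomethane, BrC(Br)(Br)Br
Why: Appel reaction (SN2 displacement at the primary carbon) leaves the adjacent stereocentre unchanged.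

Step 5
Reactants: 5 bromoalkene
Product: 7 (4S)-5-bromo-4-methylpentan-1-ol, via alkylborane 6 (not isolated)
Conditions: 9-BBN, THF, 0 °C to rt; then H2O2, aq. NaOAc, 0 °C
Reagents that add atoms: hydrogen peroxide, OO
Why: Anti-Markovnikov hydroboration–oxidation with the bulky 9-BBN gives the terminal alcohol, and the buffered peroxide oxidation spares the primary bromide.

Step 6
Reactants: 7 bromo alcohol
Product: 8 {[(4S)-5-bromo-4-methylpentyl]oxy}(tert-butyl)diphenylsilane
Conditions: t-BuPh2SiCl, imidazole, CH2Cl2, rt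
Reagents that add atoms: tert-butyl(chloro)diphenylsilane, CC(C)(C)[Si](Cl)(c1ccccc1)c1ccccc1
Why: Imidazole-promoted silylation gives a primary silyl ether that survives the Grignard, ozone, amide-base and mild-acid steps ahead.

**Fragment B (C6 and its one-carbon substituent)**

Step 7
Reactants: 9 3,3-diethoxyprop-1-ene (acrolein diethyl acetal)
Product: 10 2,3-dibromo-1,1-diethoxypropane
Conditions: Br2, CH2Cl2, −20 °C
Reagents that add atoms: bromine, BrBr
Why: Electrophilic anti addition of bromine to the alkene leaves the acetal untouched.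

Step 8
Reactants: 10 dibromide
Product: 11 2-bromo-3,3-diethoxyprop-1-ene
Conditions: KOt-Bu, THF, 0 °C
Reagents that add atoms: none
Why: E2 dehydrobromination removes the acidic C2 hydrogen together with the primary bromide, which leaves the bromine on the internal alkene carbon.

**Fragment C (core)**

Step 9
Reactants: 12 ethyl (3S)-4-chloro-3-hydroxybutanoate
Product: 13 ethyl (3S)-3-hydroxy-4-iodobutanoate
Conditions: NaI, butan-2-one, reflux
Reagents that add atoms: sodium iodide, [Na+].[I-]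
Why: Finkelstein halide exchange (SN2 at the primary carbon, driven by precipitation of NaCl) does not involve the carbinol stereocentre.

Step 10
Reactants: 13 iodohydrin
Product: 14 ethyl [(2S)-oxiran-2-yl]acetate
Conditions: Ag2O, DME, rt, dark
Reagents that add atoms: none
Why: Silver-assisted intramolecular Williamson etherification closes the epoxide under non-basic conditions that do not isomerise the β,γ-epoxy ester, with the C–O stereocentre retained.

Step 11
Reactants: 11 bromoalkene; 14 epoxide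
Product: 17 ethyl (3R)-5-(diethoxymethyl)-3-hydroxyhex-5-enoate, via alkenyllithium 15 (not isolated), via alkenylmagnesium bromide 16 (not isolated)
Conditions: 11, t-BuLi (2 equiv), Et2O, −78 °C; MgBr2·OEt2, −78 to −40 °C; then CuI (10 mol %), 14, THF, −40 to −20 °C
Reagents that add atoms: none
Why: Bromine–lithium exchange, transmetalation to magnesium and copper-catalysed SN2 opening of the epoxide at its CH2 terminus give the homoallylic alcohol, the carbinol centre (future C7a) being untouched.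

Step 12
Reactants: 17 β-hydroxy ester
Product: 18 ethyl (2R,3R)-5-(diethoxymethyl)-3-hydroxy-2-(prop-2-en-1-yl)hex-5-enoate
Conditions: LiN(i-Pr)2 (2.2 equiv), THF, −78 to −20 °C; allyl bromide, DMPU, −78 to −10 °C
Reagents that add atoms: 3-bromoprop-1-ene (allyl bromide), C=CCBr
Why: Fráter–Seebach alkylation: the chelated dilithio alkoxide enolate is allylated on the face away from the carbinol substituent, which sets the future C3a anti to the hydroxyl (the relationship that later gives the cis ring fusion).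

Step 13
Reactants: 18 anti hydroxy ester
Product: 19 ethyl (2R,3R)-5-(diethoxymethyl)-2-(prop-2-en-1-yl)-3-[(triethylsilyl)oxy]hex-5-enoate
Conditions: Et3SiCl, imidazole, DMAP (cat.), CH2Cl2, 0 °C to rt
Reagents that add atoms: chlorotriethylsilane, CC[Si](Cl)(CC)CC
Why: Silylation masks the hydroxyl as a poor β-leaving group for the later carbonyl chemistry, and the triethylsilyl ether can be removed later beside the bulkier silyl ether.

Step 14
Reactants: 19 silyloxy ester
Product: 20 (2R,3R)-5-(diethoxymethyl)-N-methoxy-N-methyl-2-(prop-2-en-1-yl)-3-[(triethylsilyl)oxy]hex-5-enamide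
Conditions: MeNH(OMe)·HCl, i-PrMgCl, THF, −20 to 0 °C
Reagents that add atoms: N,O-dimethylhydroxylamine hydrochloride, CNOC.Cl
Why: Aminolysis of the ester by the chloromagnesium amide gives the Weinreb amide under conditions that neither epimerise the α-centre nor affect the acetal.

**Union and endgame**

Step 15
Reactants: 8 bromide; 20 Weinreb amide
Product: 22 (4R,5R,8S)-11-{[tert-butyl(diphenyl)silyl]oxy}-2-(diethoxymethyl)-8-methyl-5-(prop-2-en-1-yl)-4-[(triethylsilyl)oxy]undec-1-en-6-one, via Grignard reagent 21 (not isolated)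
Conditions: 8, Mg, THF, 40 °C; then 20, THF, 0 °C to rt
Reagents that add atoms: none
Why: Grignard formation and Weinreb ketone synthesis: the magnesium-chelated tetrahedral adduct does not collapse until work-up, so the ketone forms without over-addition and the α-stereocentre stays intact.

Step 16
Reactants: 22 dienyl ketone
Product: 24 (3R,4R)-3-[(3S)-6-{[tert-butyl(diphenyl)silyl]oxy}-3-methylhexanoyl]-7,7-diethoxy-6-oxo-4-[(triethylsilyl)oxy]heptanoic acid, via keto aldehyde 23 (not isolated)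
Conditions: O3, MeCN/H2O (9:1), 0 °C; then NaClO2, NaH2PO4, 0 °C to rt
Reagents that add atoms: ozone, [O-][O+]=O; water, O; sodium chlorite, [Na+].[O-]Cl=O
Why: Ozonolysis in wet acetonitrile cleaves both terminal alkenes to the α-keto acetal and an aldehyde, and the in-situ Pinnick oxidation (the H2O2 formed scavenges hypochlorite) takes only the aldehyde to the acid without touching a stereocentre.

Step 17
Reactants: 24 diketo acid
Product: 26 2-[(1R,6R)-3-[(2S)-5-{[tert-butyl(diphenyl)silyl]oxy}pentan-2-yl]-4-(diethoxymethyl)-2-oxo-6-[(triethylsilyl)oxy]cyclohex-3-en-1-yl]acetic acid, via aldol adduct 25 (not isolated)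
Conditions: pyrrolidine, AcOH, toluene, 50 °C
Reagents that add atoms: none
Why: Intramolecular aldol condensation under enamine catalysis: the enamine of the hindered ketone forms on its CH2 side and attacks the activated α-keto acetal carbonyl (whose own α-carbon could only close a four-membered ring), and dehydration gives the tetrasubstituted cyclohexenone without creating or touching a stereocentre.

Step 18
Reactants: 26 enone acid
Product: 28 (3aR,7aR)-5-[(2S)-5-{[tert-butyl(diphenyl)silyl]oxy}pentan-2-yl]-6-(diethoxymethyl)-3,3a,7,7a-tetrahydro-1-benzofuran-2,4-dione, via hydroxy acid 27 (not isolated)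
Conditions: HF·pyridine, pyridine, THF, 0 °C to rt
Reagents that add atoms: none
Why: Buffered HF·pyridine cleaves only the secondary triethylsilyl ether, and the freed C7a hydroxyl lactonises at once with the cis acetic acid arm to the cis-fused γ-lactone while the bulkier silyl ether and the acetal survive.

Step 19
Reactants: 28 enone lactone
Product: 29 (3aS,4R,7aR)-5-[(2S)-5-{[tert-butyl(diphenyl)silyl]oxy}pentan-2-yl]-6-(diethoxymethyl)-4-hydroxy-3a,4,7,7a-tetrahydro-1-benzofuran-2(3H)-one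
Conditions: NaBH4, CeCl3·7H2O, MeOH/CH2Cl2, −78 °C
Reagents that add atoms: none
Why: Luche 1,2-reduction: hydride attacks the ketone from the convex face of the cis-fused bicycle (the face of H3a and H7a), placing the new C4 hydroxyl on the lactone face (4R).

Step 20
Reactants: 29 cis hydroxy lactone
Product: 32 (3aS,4R,7aR)-5-[(2S)-5-{[tert-butyl(diphenyl)silyl]oxy}pentan-2-yl]-6-(diethoxymethyl)-4-hydroxy-3-methylidene-3a,4,7,7a-tetrahydro-1-benzofuran-2(3H)-one, via Mannich base 30 (not isolated), via methiodide 31 (not isolated)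
Conditions: LiN(i-Pr)2 (2.5 equiv), THF, −78 °C; Me2N=CH2+ I−, −78 to −20 °C; then MeI, MeOH, rt; then aq. NaHCO3, CH2Cl2, rt
Reagents that add atoms: dimethyl(methylidene)ammonium iodide, C=[N+](C)C.[I-]
Why: α-Methylenation by Mannich reaction of the lactone enolate (formed beside the alkoxide) with the iminium salt, N-methylation and base-induced β-elimination of trimethylamine; C3 ends sp2, so its transient configuration is irrelevant.

Step 21
Reactants: 32 cis hydroxy methylene lactone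
Product: 33 (3aR,4S,7aR)-5-[(2S)-5-{[tert-butyl(diphenyl)silyl]oxy}pentan-2-yl]-6-(diethoxymethyl)-3-methylidene-2-oxo-2,3,3a,4,7,7a-hexahydro-1-benzofuran-4-yl 2-methylprop-2-enoate
Conditions: methacrylic acid, PPh3, DIAD, toluene, 0 °C to rt
Reagents that add atoms: 2-methylprop-2-enoic acid, C=C(C)C(=O)O
Why: Mitsunobu esterification: methacrylate displaces the oxyphosphonium group with SN2 inversion from the open convex face, giving the (4S) ester trans to the lactone ring as in the target.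

Step 22
Reactants: 33 silyl acetal ester
Product: 34 (3aR,4S,7aR)-6-formyl-5-[(2S)-5-hydroxypentan-2-yl]-3-methylidene-2-oxo-2,3,3a,4,7,7a-hexahydro-1-benzofuran-4-yl 2-methylprop-2-enoate
Conditions: HF·pyridine, THF, 0 °C to rt; then H2O, rt
Reagents that add atoms: water, O
Why: Fluoride cleaves the silyl ether and the aqueous acidic medium hydrolyses the allylic diethyl acetal to the conjugated aldehyde, conditions under which both esters and the methylene lactone are stable.

Step 23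
Reactants: 34 hydroxy enal
Product: 35 (3aR,4S,7aR)-6-(hydroxymethyl)-5-[(2S)-5-hydroxypentan-2-yl]-3-methylidene-2-oxo-2,3,3a,4,7,7a-hexahydro-1-benzofuran-4-yl 2-methylprop-2-enoate (CNP0142089.2)
Conditions: NaBH4, CeCl3·7H2O, MeOH, −78 °C
Reagents that add atoms: none
Why: Luche reduction is selective for 1,2-reduction of the conjugated aldehyde at −78 °C over the methacrylate, the lactone and the exocyclic enoate, and creates no stereocentre.

## Compound list

1 | (4R)-4-benzyl-1,3-oxazolidin-2-one | O=C1N[C@H](Cc2ccccc2)CO1 | starting material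
2 | (4R)-4-benzyl-3-propanoyl-1,3-oxazolidin-2-one | CCC(=O)N1[C@H](Cc2ccccc2)COC1=O | intermediate
3 | (4R)-4-benzyl-3-[(2S)-2-methylpent-4-enoyl]-1,3-oxazolidin-2-one | C=CC[C@H](C)C(=O)N1[C@H](Cc2ccccc2)COC1=O | intermediate
4 | (2S)-2-methylpent-4-en-1-ol | C=CC[C@H](C)CO | intermediate
5 | (4S)-5-bromo-4-methylpent-1-ene | C=CC[C@H](C)CBr | intermediate
6 | 9-[(4S)-5-bromo-4-methylpentyl]-9-borabicyclo[3.3.1]nonane (formed in situ) | BrC[C@@H](C)CCCB1C2CCCC1CCC2 | intermediate
7 | (4S)-5-bromo-4-methylpentan-1-ol | OCCC[C@H](C)CBr | intermediate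
8 | {[(4S)-5-bromo-4-methylpentyl]oxy}(tert-butyl)diphenylsilane | BrC[C@@H](C)CCCO[Si](c1ccccc1)(c1ccccc1)C(C)(C)C | intermediate
9 | 3,3-diethoxyprop-1-ene (acrolein diethyl acetal) | C=CC(OCC)OCC | starting material
10 | 2,3-dibromo-1,1-diethoxypropane (racemic) | BrCC(Br)C(OCC)OCC | intermediate
11 | 2-bromo-3,3-diethoxyprop-1-ene | C=C(Br)C(OCC)OCC | intermediate
12 | ethyl (3S)-4-chloro-3-hydroxybutanoate | CCOC(=O)C[C@H](O)CCl | starting material
13 | ethyl (3S)-3-hydroxy-4-iodobutanoate | CCOC(=O)C[C@H](O)CI | intermediate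
14 | ethyl [(2S)-oxiran-2-yl]acetate | CCOC(=O)C[C@H]1CO1 | intermediate
15 | (3,3-diethoxyprop-1-en-2-yl)lithium (formed in situ) | [Li]C(=C)C(OCC)OCC | intermediate
16 | bromo(3,3-diethoxyprop-1-en-2-yl)magnesium (formed in situ) | Br[Mg]C(=C)C(OCC)OCC | intermediate
17 | ethyl (3R)-5-(diethoxymethyl)-3-hydroxyhex-5-enoate | CCOC(=O)C[C@H](O)CC(=C)C(OCC)OCC | intermediate
18 | ethyl (2R,3R)-5-(diethoxymethyl)-3-hydroxy-2-(prop-2-en-1-yl)hex-5-enoate | CCOC(=O)[C@H](CC=C)[C@H](O)CC(=C)C(OCC)OCC | intermediate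
19 | ethyl (2R,3R)-5-(diethoxymethyl)-2-(prop-2-en-1-yl)-3-[(triethylsilyl)oxy]hex-5-enoate | CCOC(=O)[C@H](CC=C)[C@H](O[Si](CC)(CC)CC)CC(=C)C(OCC)OCC | intermediate
20 | (2R,3R)-5-(diethoxymethyl)-N-methoxy-N-methyl-2-(prop-2-en-1-yl)-3-[(triethylsilyl)oxy]hex-5-enamide | CON(C)C(=O)[C@H](CC=C)[C@H](O[Si](CC)(CC)CC)CC(=C)C(OCC)OCC | intermediate
21 | bromo[(2S)-5-{[tert-butyl(diphenyl)silyl]oxy}-2-methylpentyl]magnesium (formed in situ) | Br[Mg]C[C@@H](C)CCCO[Si](c1ccccc1)(c1ccccc1)C(C)(C)C | intermediate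
22 | (4R,5R,8S)-11-{[tert-butyl(diphenyl)silyl]oxy}-2-(diethoxymethyl)-8-methyl-5-(prop-2-en-1-yl)-4-[(triethylsilyl)oxy]undec-1-en-6-one | CC(C)(C)[Si](c1ccccc1)(c1ccccc1)OCCC[C@H](C)CC(=O)[C@H](CC=C)[C@H](O[Si](CC)(CC)CC)CC(=C)C(OCC)OCC | intermediate
23 | (3R,4R)-3-[(3S)-6-{[tert-butyl(diphenyl)silyl]oxy}-3-methylhexanoyl]-7,7-diethoxy-6-oxo-4-[(triethylsilyl)oxy]heptanal (formed in situ) | CC(C)(C)[Si](c1ccccc1)(c1ccccc1)OCCC[C@H](C)CC(=O)[C@H](CC=O)[C@H](O[Si](CC)(CC)CC)CC(=O)C(OCC)OCC | intermediate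
24 | (3R,4R)-3-[(3S)-6-{[tert-butyl(diphenyl)silyl]oxy}-3-methylhexanoyl]-7,7-diethoxy-6-oxo-4-[(triethylsilyl)oxy]heptanoic acid | CC(C)(C)[Si](c1ccccc1)(c1ccccc1)OCCC[C@H](C)CC(=O)[C@H](CC(=O)O)[C@H](O[Si](CC)(CC)CC)CC(=O)C(OCC)OCC | intermediate
25 | 2-[(1R,6R)-3-[(2S)-5-{[tert-butyl(diphenyl)silyl]oxy}pentan-2-yl]-4-(diethoxymethyl)-4-hydroxy-2-oxo-6-[(triethylsilyl)oxy]cyclohexyl]acetic acid (ring C3 and C4 as formed; formed in situ) | O=C1C([C@@H](C)CCCO[Si](c2ccccc2)(c2ccccc2)C(C)(C)C)C(O)(C(OCC)OCC)C[C@@H](O[Si](CC)(CC)CC)[C@H]1CC(=O)O | intermediate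
26 | 2-[(1R,6R)-3-[(2S)-5-{[tert-butyl(diphenyl)silyl]oxy}pentan-2-yl]-4-(diethoxymethyl)-2-oxo-6-[(triethylsilyl)oxy]cyclohex-3-en-1-yl]acetic acid | O=C1C([C@@H](C)CCCO[Si](c2ccccc2)(c2ccccc2)C(C)(C)C)=C(C(OCC)OCC)C[C@@H](O[Si](CC)(CC)CC)[C@H]1CC(=O)O | intermediate
27 | 2-[(1R,6R)-3-[(2S)-5-{[tert-butyl(diphenyl)silyl]oxy}pentan-2-yl]-4-(diethoxymethyl)-6-hydroxy-2-oxocyclohex-3-en-1-yl]acetic acid (formed in situ) | O=C1C([C@@H](C)CCCO[Si](c2ccccc2)(c2ccccc2)C(C)(C)C)=C(C(OCC)OCC)C[C@@H](O)[C@H]1CC(=O)O | intermediate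
28 | (3aR,7aR)-5-[(2S)-5-{[tert-butyl(diphenyl)silyl]oxy}pentan-2-yl]-6-(diethoxymethyl)-3,3a,7,7a-tetrahydro-1-benzofuran-2,4-dione (cis-fused) | O=C1C([C@@H](C)CCCO[Si](c3ccccc3)(c3ccccc3)C(C)(C)C)=C(C(OCC)OCC)C[C@H]2OC(=O)C[C@@H]12 | intermediate
29 | (3aS,4R,7aR)-5-[(2S)-5-{[tert-butyl(diphenyl)silyl]oxy}pentan-2-yl]-6-(diethoxymethyl)-4-hydroxy-3a,4,7,7a-tetrahydro-1-benzofuran-2(3H)-one (4-OH cis to the lactone ring) | O[C@H]1C([C@@H](C)CCCO[Si](c3ccccc3)(c3ccccc3)C(C)(C)C)=C(C(OCC)OCC)C[C@H]2OC(=O)C[C@@H]12 | intermediate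
30 | (3aS,4R,7aR)-5-[(2S)-5-{[tert-butyl(diphenyl)silyl]oxy}pentan-2-yl]-6-(diethoxymethyl)-3-[(dimethylamino)methyl]-4-hydroxy-3a,4,7,7a-tetrahydro-1-benzofuran-2(3H)-one (C3 epimers; formed in situ) | O[C@H]1C([C@@H](C)CCCO[Si](c3ccccc3)(c3ccccc3)C(C)(C)C)=C(C(OCC)OCC)C[C@H]2OC(=O)C(CN(C)C)[C@@H]12 | intermediate
31 | {[(3aS,4R,7aR)-5-[(2S)-5-{[tert-butyl(diphenyl)silyl]oxy}pentan-2-yl]-6-(diethoxymethyl)-4-hydroxy-2-oxo-2,3,3a,4,7,7a-hexahydro-1-benzofuran-3-yl]methyl}trimethylammonium iodide (formed in situ) | O[C@H]1C([C@@H](C)CCCO[Si](c3ccccc3)(c3ccccc3)C(C)(C)C)=C(C(OCC)OCC)C[C@H]2OC(=O)C(C[N+](C)(C)C)[C@@H]12.[I-] | intermediate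
32 | (3aS,4R,7aR)-5-[(2S)-5-{[tert-butyl(diphenyl)silyl]oxy}pentan-2-yl]-6-(diethoxymethyl)-4-hydroxy-3-methylidene-3a,4,7,7a-tetrahydro-1-benzofuran-2(3H)-one | O[C@H]1C([C@@H](C)CCCO[Si](c3ccccc3)(c3ccccc3)C(C)(C)C)=C(C(OCC)OCC)C[C@H]2OC(=O)C(=C)[C@@H]12 | intermediate
33 | (3aR,4S,7aR)-5-[(2S)-5-{[tert-butyl(diphenyl)silyl]oxy}pentan-2-yl]-6-(diethoxymethyl)-3-methylidene-2-oxo-2,3,3a,4,7,7a-hexahydro-1-benzofuran-4-yl 2-methylprop-2-enoate | C=C(C)C(=O)O[C@@H]1C([C@@H](C)CCCO[Si](c3ccccc3)(c3ccccc3)C(C)(C)C)=C(C(OCC)OCC)C[C@H]2OC(=O)C(=C)[C@@H]12 | intermediate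
34 | (3aR,4S,7aR)-6-formyl-5-[(2S)-5-hydroxypentan-2-yl]-3-methylidene-2-oxo-2,3,3a,4,7,7a-hexahydro-1-benzofuran-4-yl 2-methylprop-2-enoate | C=C(C)C(=O)O[C@@H]1C([C@@H](C)CCCO)=C(C=O)C[C@H]2OC(=O)C(=C)[C@@H]12 | intermediate
35 | (3aR,4S,7aR)-6-(hydroxymethyl)-5-[(2S)-5-hydroxypentan-2-yl]-3-methylidene-2-oxo-2,3,3a,4,7,7a-hexahydro-1-benzofuran-4-yl 2-methylprop-2-enoate | C=C(C)C(=O)O[C@@H]1C([C@@H](C)CCCO)=C(CO)C[C@H]2OC(=O)C(=C)[C@@H]12 | target

## Step count and risks

Total step count: 23.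
Longest linear sequence: 15 steps (steps 9–23; the lines through steps 1–6 and through steps 7–8 are equally long), which is 65 % of the total.

Three steps most likely to fail:

Step 17 (ring-closing aldol condensation). A CH2 next to a branched carbon must add to a hindered ketone and the aldol must dehydrate to a tetrasubstituted enone, while the β-silyloxy group can be lost by elimination and the product can aromatise. The fallback replaces the aldol by an intramolecular Horner–Wadsworth–Emmons olefination, which needs only the most acidic C–H. It sets out from 20 (with 8) and comes back at 26. Arbuzov reaction of 8 with P(OEt)3 at 150 °C gives diethyl phosphonate F1. Its lithio derivative (n-BuLi, THF, −78 °C, 2 equiv) is acylated by 20 to give β-keto phosphonate F2. The ozonolysis–chlorite protocol of step 16 then leads through keto aldehyde F3 to keto acid phosphonate F4. K2CO3 and 18-crown-6 in toluene at 60 °C close the ring to 26.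

Step 20 (α-methylenation beside a free cis hydroxyl). The dianion may be hard to form cleanly, the alkoxide can shift the lactone to the C4 oxygen on warming, and the hindered Mannich base may resist quaternisation. The fallback uses an aldol with formaldehyde followed by dehydration instead of the Mannich–elimination sequence. It sets out from 29 and comes back at 32. The dianion of 29 (LiN(i-Pr)2, 2.5 equiv, THF, −78 °C) is quenched cold with monomeric CH2O gas to give hydroxymethyl lactone F5. MsCl (1.1 equiv) and Et3N at −20 °C convert only the primary hydroxyl into primary mesylate F6, which is not isolated, and DBU at rt eliminates it to 32.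

Step 21 (Mitsunobu inversion with methacrylic acid). The hindered allylic oxyphosphonium ion can eliminate to a diene instead of being displaced, PPh3 can add to the methylene lactone, and the step depends on the facial selectivity of step 19. The fallback sets the C4 configuration by a catalyst-controlled reduction and then acylates with retention. It sets out from 28 and comes back at 33. Reduction of 28 with catecholborane and (3aR)-1-methyl-3,3-diphenyltetrahydro-1H,3H-pyrrolo[1,2-c][1,3,2]oxazaborole (20 mol %) in toluene at −78 °C, the alkenyl side acting as the large group, gives trans alcohol F7. The methylenation of step 20 applied to F7 leads through Mannich base F8 and methiodide F9 to trans hydroxy methylene lactone F10. Methacrylic anhydride, Et3N and DMAP in CH2Cl2 at 0 °C then give 33.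

## Further compounds

F1 | step 17 | diethyl [(2S)-5-{[tert-butyl(diphenyl)silyl]oxy}-2-methylpentyl]phosphonate | CCOP(=O)(OCC)C[C@@H](C)CCCO[Si](c1ccccc1)(c1ccccc1)C(C)(C)C
F2 | step 17 | diethyl [(4R,5R,8S)-11-{[tert-butyl(diphenyl)silyl]oxy}-2-(diethoxymethyl)-8-methyl-6-oxo-5-(prop-2-en-1-yl)-4-[(triethylsilyl)oxy]undec-1-en-7-yl]phosphonate (C7 epimers) | CCOP(=O)(OCC)C([C@@H](C)CCCO[Si](c1ccccc1)(c1ccccc1)C(C)(C)C)C(=O)[C@H](CC=C)[C@H](O[Si](CC)(CC)CC)CC(=C)C(OCC)OCC
F3 | step 17 | (3R,4R)-3-[(3S)-6-{[tert-butyl(diphenyl)silyl]oxy}-2-(diethoxyphosphoryl)-3-methylhexanoyl]-7,7-diethoxy-6-oxo-4-[(triethylsilyl)oxy]heptanal (epimers at the phosphorus-bearing carbon) | CCOP(=O)(OCC)C([C@@H](C)CCCO[Si](c1ccccc1)(c1ccccc1)C(C)(C)C)C(=O)[C@H](CC=O)[C@H](O[Si](CC)(CC)CC)CC(=O)C(OCC)OCC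
F4 | step 17 | (3R,4R)-3-[(3S)-6-{[tert-butyl(diphenyl)silyl]oxy}-2-(diethoxyphosphoryl)-3-methylhexanoyl]-7,7-diethoxy-6-oxo-4-[(triethylsilyl)oxy]heptanoic acid (epimers at the phosphorus-bearing carbon) | CCOP(=O)(OCC)C([C@@H](C)CCCO[Si](c1ccccc1)(c1ccccc1)C(C)(C)C)C(=O)[C@H](CC(=O)O)[C@H](O[Si](CC)(CC)CC)CC(=O)C(OCC)OCC
F5 | step 20 | (3aS,4R,7aR)-5-[(2S)-5-{[tert-butyl(diphenyl)silyl]oxy}pentan-2-yl]-6-(diethoxymethyl)-4-hydroxy-3-(hydroxymethyl)-3a,4,7,7a-tetrahydro-1-benzofuran-2(3H)-one (C3 epimers) | O[C@H]1C([C@@H](C)CCCO[Si](c3ccccc3)(c3ccccc3)C(C)(C)C)=C(C(OCC)OCC)C[C@H]2OC(=O)C(CO)[C@@H]12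
F6 | step 20 | [(3aS,4R,7aR)-5-[(2S)-5-{[tert-butyl(diphenyl)silyl]oxy}pentan-2-yl]-6-(diethoxymethyl)-4-hydroxy-2-oxo-2,3,3a,4,7,7a-hexahydro-1-benzofuran-3-yl]methyl methanesulfonate (C3 epimers) | O[C@H]1C([C@@H](C)CCCO[Si](c3ccccc3)(c3ccccc3)C(C)(C)C)=C(C(OCC)OCC)C[C@H]2OC(=O)C(COS(C)(=O)=O)[C@@H]12
F7 | step 21 | (3aS,4S,7aR)-5-[(2S)-5-{[tert-butyl(diphenyl)silyl]oxy}pentan-2-yl]-6-(diethoxymethyl)-4-hydroxy-3a,4,7,7a-tetrahydro-1-benzofuran-2(3H)-one (4-OH trans to the lactone ring) | O[C@@H]1C([C@@H](C)CCCO[Si](c3ccccc3)(c3ccccc3)C(C)(C)C)=C(C(OCC)OCC)C[C@H]2OC(=O)C[C@@H]12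
F8 | step 21 | (3aS,4S,7aR)-5-[(2S)-5-{[tert-butyl(diphenyl)silyl]oxy}pentan-2-yl]-6-(diethoxymethyl)-3-[(dimethylamino)methyl]-4-hydroxy-3a,4,7,7a-tetrahydro-1-benzofuran-2(3H)-one (C3 epimers) | O[C@@H]1C([C@@H](C)CCCO[Si](c3ccccc3)(c3ccccc3)C(C)(C)C)=C(C(OCC)OCC)C[C@H]2OC(=O)C(CN(C)C)[C@@H]12
F9 | step 21 | {[(3aS,4S,7aR)-5-[(2S)-5-{[tert-butyl(diphenyl)silyl]oxy}pentan-2-yl]-6-(diethoxymethyl)-4-hydroxy-2-oxo-2,3,3a,4,7,7a-hexahydro-1-benzofuran-3-yl]methyl}trimethylammonium iodide | O[C@@H]1C([C@@H](C)CCCO[Si](c3ccccc3)(c3ccccc3)C(C)(C)C)=C(C(OCC)OCC)C[C@H]2OC(=O)C(C[N+](C)(C)C)[C@@H]12.[I-]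
F10 | step 21 | (3aS,4S,7aR)-5-[(2S)-5-{[tert-butyl(diphenyl)silyl]oxy}pentan-2-yl]-6-(diethoxymethyl)-4-hydroxy-3-methylidene-3a,4,7,7a-tetrahydro-1-benzofuran-2(3H)-one | O[C@@H]1C([C@@H](C)CCCO[Si](c3ccccc3)(c3ccccc3)C(C)(C)C)=C(C(OCC)OCC)C[C@H]2OC(=O)C(=C)[C@@H]12
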